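**Retrosynthetic overview**

1. Target 46 ← O-sulfation of alcohol 43 ← B-alkyl Suzuki coupling (C16–C3' bond) of the 9-BBN adduct of alkene 33 with bromolactam 40; the lactam ring is made separately from 3-methylbutan-1-amine and 2,5-dimethoxy-2,5-dihydrofuran.
2. C13 ← Evans allylation of imide 27 (acid 24 on (R)-4-benzyloxazolidin-2-one); the carboxyl carbon becomes the CH2O–SO3H carbon.
3. Ring A ← C2 deoxygenation (dithiolane, Raney Ni) of enone 18 ← aldol condensation C1–C10 with equilibration of C5 ← Mukaiyama–Michael C5–C4 bond between silyl enol ether 14 and mesityl oxide.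
4. Ring B ketone 11 ← enone 6 by copper-catalysed asymmetric conjugate methylation at C8 and enolate methylation at C9. The strategy rests on ring B (C5–C10): the C8 and C9 methyls are trans and the C9 chain (C11) is cis to the C8 methyl, which is the outcome when the chain is on C9 before either methyl arrives.
5. Ring order: ring B is bought as 2-iodocyclohex-2-en-1-one, ring A closes in step 6, the lactam ring forms in step 15 and is joined in step 17.

Key step: step 3

Numbering: decalin C1–C10 (C1=C10 alkene, C4 gem-dimethyl, C5 ring-fusion CH, C8 CH–CH3, C9 quaternary); chain C11, C12, C13 (bearing CH2O), C14–C16; lactam C3' is bonded to C16.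
Abbreviation: Dec = (1R,2R,4aS)-1,2,5,5-tetramethyl-1,2,3,4,4a,5,6,7-octahydronaphthalen-1-yl, the decalin attached through C9, with H-5, the C8 methyl and the chain on one face and the C9 methyl on the other.
Assumption: the aminophosphine enantiomer named in step 3 is taken to deliver methyl to the Re face of C8; if its sense of induction is the reverse, its mirror image is used.
Assumption: the hydrogen sulfate is isolated as the free acid drawn in the target SMILES, after cation exchange.

**Route**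

Step 1
Reactants: 1 but-3-en-1-ol; 2 chlorotriisopropylsilane
Product: 3 (but-3-en-1-yloxy)triisopropylsilane
Conditions: imidazole, DMF, rt
Reagents that add atoms: chlorotriisopropylsilane 2, CC(C)[Si](Cl)(C(C)C)C(C)C
Why: Standard silyl ether protection of a primary alcohol; triisopropylsilyl is chosen over tert-butyldimethylsilyl because the ether has to outlast TiCl4, hot methoxide and BF3·OEt2 before its removal in step 9.

Step 2
Reactants: 3 (but-3-en-1-yloxy)triisopropylsilane; 4 2-iodocyclohex-2-en-1-one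
Product: 6 2-[4-(triisopropylsilyloxy)butyl]cyclohex-2-en-1-one, via 9-[4-(triisopropylsilyloxy)butyl]-9-borabicyclo[3.3.1]nonane 5 (not isolated)
Conditions: 9-BBN, THF, 0 °C → rt; then 4, PdCl2(dppf) (5 mol %), AsPh3, Cs2CO3, DMF–THF–H2O, rt
Reagents that add atoms: 2-iodocyclohex-2-en-1-one 4, O=C1CCCC=C1I
Why: Anti-Markovnikov hydroboration gives the primary B-alkyl-9-BBN, which should undergo B-alkyl Suzuki–Miyaura coupling with the α-iodoenone (oxidative addition of zerovalent palladium into the C–I bond, base-assisted transmetalation, reductive elimination) without touching the enone.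

Step 3
Reactants: 6 2-[4-(triisopropylsilyloxy)butyl]cyclohex-2-en-1-one; 7 trimethylaluminium; 8 iodomethane
Product: 11 (2R,3R)-2,3-dimethyl-2-[4-(triisopropylsilyloxy)butyl]cyclohexan-1-one, via dimethylaluminium enolate 9 (not isolated), via lithium aluminate enolate 10 (not isolated)
Conditions: AlMe3 (1.4 equiv), CuTC [Cu(O2CC4H3S)] (5 mol %), (S,S)-Ph2P–N[CH(CH3)(2-naphthyl)]2 (10 mol %), Et2O, −30 °C; then MeLi (1.5 equiv), THF, −30 °C; HMPA, MeI (5 equiv), −30 °C → rt
Reagents that add atoms: trimethylaluminium 7, C[Al](C)C; iodomethane 8, CI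
Why: A chiral methylcopper species (monovalent copper, formed from CuTC, the aminophosphine and AlMe3) π-complexes enone 6 and transfers CH3 to the β-carbon C8 through a trivalent copper intermediate, leaving the regiodefined dimethylaluminium enolate 9 (C9=C10); MeLi turns it into the more nucleophilic lithium aluminate 10, which is C-methylated at C9 by iodomethane in an SN2 step. The closest known reaction type is the copper-catalysed asymmetric conjugate addition of trialkylaluminiums to 2-substituted cyclohex-2-enones with alkylation of the ate-activated aluminium enolate. No ring closes; the step forms the C8–CH3 and C9–CH3 bonds on the preformed ring B. C8 (R) is set by the ligand, which selects the Re face of the enone β-carbon; C9 (R) is set by the substrate, because in the tetrasubstituted enolate the C8 methyl sits pseudoaxial to avoid A(1,2) strain with the C11 chain and iodomethane enters antiperiplanar to it, so the two methyls should end trans and the chain cis to the C8 methyl. The step needs enantioface selectivity at C8, C- over O-alkylation, and methylation at C9 before the enolate can equilibrate towards C5; the non-equilibrating aluminium enolate, HMPA and an excess of the soft electrophile iodomethane are meant to secure the last two.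

Step 4
Reactants: 11 (2R,3R)-2,3-dimethyl-2-[4-(triisopropylsilyloxy)butyl]cyclohexan-1-one; 12 chlorotrimethylsilane
Product: 14 triisopropyl{4-[(1R,6R)-1,6-dimethyl-2-(trimethylsilyloxy)cyclohex-2-en-1-yl]butoxy}silane, via lithium enolate of 11 13 (not isolated)
Conditions: LDA, THF, −78 °C; TMSCl, Et3N, −78 → 0 °C; non-aqueous work-up
Reagents that add atoms: chlorotrimethylsilane 12, C[Si](C)(C)Cl
Why: C9 is quaternary, so deprotonation by LDA can only occur at the C5 methylene, and O-silylation of the enolate (enolate trapping) should give a single regioisomeric silyl enol ether.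

Step 5
Reactants: 14 triisopropyl{4-[(1R,6R)-1,6-dimethyl-2-(trimethylsilyloxy)cyclohex-2-en-1-yl]butoxy}silane; 15 4-methylpent-3-en-2-one (mesityl oxide)
Product: 16 (2R,3R,6RS)-2,3-dimethyl-6-(2-methyl-4-oxopentan-2-yl)-2-[4-(triisopropylsilyloxy)butyl]cyclohexan-1-one
Conditions: TiCl4 (1.1 equiv), CH2Cl2, −78 °C; aq. K2CO3
Reagents that add atoms: 4-methylpent-3-en-2-one 15, CC(C)=CC(C)=O
Why: Mukaiyama–Michael addition: C5 of the silyl enol ether attacks the β-carbon of TiCl4-activated mesityl oxide, forming the C5–C4 bond and the gem-dimethyl carbon C4; C5 arises as a mixture of epimers here and is settled in step 6.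

Step 6
Reactants: 16 (2R,3R,6RS)-2,3-dimethyl-6-(2-methyl-4-oxopentan-2-yl)-2-[4-(triisopropylsilyloxy)butyl]cyclohexan-1-one
Product: 18 (4aS,7R,8R)-4,4,7,8-tetramethyl-8-[4-(triisopropylsilyloxy)butyl]-4,4a,5,6,7,8-hexahydronaphthalen-2(3H)-one, via aldol ketol 17 (not isolated)
Conditions: NaOMe (0.3 equiv), MeOH, 65 °C; chromatography, minor C5 epimer resubmitted
Reagents that add atoms: none
Why: Intramolecular aldol condensation (the ring-closing half of a Robinson annulation): the methyl-ketone enolate C1 adds to the C10 ketone and E1cB loss of water gives the C1=C10 enone, while C5 (α to C10 in 16, γ in 18) equilibrates through the enolate and dienolate towards the epimer whose ring-B chair keeps the C5–C4 bond and the C8 methyl equatorial with only C11 axial (the C5 epimer needs both the C8 and C9 methyls axial); the preference is expected to be modest, hence the separation and recycling.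

Step 7
Reactants: 18 (4aS,7R,8R)-4,4,7,8-tetramethyl-8-[4-(triisopropylsilyloxy)butyl]-4,4a,5,6,7,8-hexahydronaphthalen-2(3H)-one; 19 ethane-1,2-dithiol
Product: 20 1,3-dithiolane of enone 18 at C2 (spiro dithioketal, C1=C10 retained)
Conditions: HSCH2CH2SH, BF3·OEt2 (0.3 equiv), CH2Cl2, 0 °C → rt
Reagents that add atoms: ethane-1,2-dithiol 19, SCCS
Why: Lewis-acid-catalysed dithioketalisation of the C2 ketone; as with 4-en-3-ones the double bond should stay at C1=C10 in the dithiolane, and the fully substituted C10 should not accept thiol in a conjugate sense.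

Step 8
Reactants: 20 1,3-dithiolane of enone 18
Product: 21 triisopropyl[4-(Dec)butoxy]silane
Conditions: Raney Ni (W-2, deactivated in refluxing acetone), EtOH, reflux
Reagents that add atoms: none
Why: Mozingo reductive desulfurisation replaces both C–S bonds at C2 by C–H, and the hindered trisubstituted C1=C10 bond is expected to survive on deactivated nickel.

Step 9
Reactants: 21 triisopropyl[4-(Dec)butoxy]silane
Product: 22 4-(Dec)butan-1-ol
Conditions: TBAF, THF, rt
Reagents that add atoms: none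
Why: Fluoride-mediated desilylation frees the primary alcohol.

Step 10
Reactants: 22 4-(Dec)butan-1-ol
Product: 24 4-(Dec)butanoic acid, via 4-(Dec)butanal 23 (not isolated)
Conditions: TEMPO (20 mol %), PhI(OAc)2 (2.2 equiv), MeCN–H2O 1:1, rt
Reagents that add atoms: water, O
Why: Oxoammonium (TEMPO) oxidation with PhI(OAc)2 as terminal oxidant takes the primary alcohol through the aldehyde hydrate to the acid without affecting the trisubstituted alkene.

Step 11
Reactants: 24 4-(Dec)butanoic acid; 25 (R)-4-benzyl-1,3-oxazolidin-2-one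
Product: 27 (4R)-4-benzyl-3-[4-(Dec)butanoyl]-1,3-oxazolidin-2-one, via mixed pivalic anhydride 26 (not isolated)
Conditions: PivCl, Et3N, THF, −20 °C; then 25, LiCl, rt
Reagents that add atoms: (R)-4-benzyl-1,3-oxazolidin-2-one 25, O=C1OC[C@@H](Cc2ccccc2)N1
Why: N-Acylation of the Evans auxiliary through the mixed pivalic anhydride (LiCl/Et3N variant), the oxazolidinone attacking the less hindered acyl carbon.

Step 12
Reactants: 27 (4R)-4-benzyl-3-[4-(Dec)butanoyl]-1,3-oxazolidin-2-one; 28 3-iodoprop-1-ene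
Product: 30 (4R)-4-benzyl-3-{(2S)-2-[2-(Dec)ethyl]pent-4-enoyl}-1,3-oxazolidin-2-one, via sodium (Z)-enolate of 27 29 (not isolated)
Conditions: NaHMDS, THF, −78 °C; allyl iodide, −78 → −45 °C
Reagents that add atoms: 3-iodoprop-1-ene 28, C=CCI
Why: Evans asymmetric alkylation: the chelated sodium (Z)-enolate should be allylated on the face opposite the benzyl group of the (R)-auxiliary, which sets C13 in the configuration that becomes (R) in the target.

Step 13
Reactants: 30 (4R)-4-benzyl-3-{(2S)-2-[2-(Dec)ethyl]pent-4-enoyl}-1,3-oxazolidin-2-one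
Product: 31 (2S)-2-[2-(Dec)ethyl]pent-4-en-1-ol
Conditions: LiBH4, MeOH (1.1 equiv), Et2O, 0 °C
Reagents that add atoms: none
Why: Reductive cleavage of the N-acyl oxazolidinone by LiBH4 (hydride attack at the exocyclic carbonyl) should give the primary alcohol without epimerising C13 and return the auxiliary.

Step 14
Reactants: 31 (2S)-2-[2-(Dec)ethyl]pent-4-en-1-ol; 32 tert-butylchlorodimethylsilane
Product: 33 tert-butyl{[(2S)-2-[2-(Dec)ethyl]pent-4-en-1-yl]oxy}dimethylsilane
Conditions: imidazole, CH2Cl2, rt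
Reagents that add atoms: tert-butylchlorodimethylsilane 32, CC(C)(C)[Si](C)(C)Cl
Why: Silyl ether protection keeps the hydroxyl from consuming 9-BBN and from interfering in the cross-coupling.

Step 15
Reactants: 34 3-methylbutan-1-amine; 35 2,5-dimethoxy-2,5-dihydrofuran
Product: 37 1-(3-methylbutyl)-1,5-dihydro-2H-pyrrol-2-one, via (Z)-but-2-enedial 36 (not isolated)
Conditions: aq. HCl, H2O, rt; then NaHCO3
Reagents that add atoms: 2,5-dimethoxy-2,5-dihydrofuran 35, COC1C=CC(OC)O1
Why: Known condensation of primary amines with 2,5-dimethoxy-2,5-dihydrofuran in aqueous acid: acetal hydrolysis gives (Z)-but-2-enedial, double condensation with the amine and loss of water give the N-alkyl-2-hydroxypyrrole, whose tautomer is the α,β-unsaturated γ-lactam.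

Step 16
Reactants: 37 1-(3-methylbutyl)-1,5-dihydro-2H-pyrrol-2-one; 38 bromine
Product: 40 3-bromo-1-(3-methylbutyl)-1,5-dihydro-2H-pyrrol-2-one, via 3,4-dibromo-1-(3-methylbutyl)pyrrolidin-2-one 39 (not isolated)
Conditions: Br2, CH2Cl2, 0 °C; then Et3N, 0 °C → rt
Reagents that add atoms: bromine 38, BrBr
Why: Bromination–dehydrobromination: bromine adds across C3=C4 and E1cB elimination (the acidic C3–H is removed, bromide leaves from C4) should give the α-bromo unsaturated lactam.

Step 17
Reactants: 33 tert-butyl{[(2S)-2-[2-(Dec)ethyl]pent-4-en-1-yl]oxy}dimethylsilane; 40 3-bromo-1-(3-methylbutyl)-1,5-dihydro-2H-pyrrol-2-one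
Product: 42 3-[(4R)-4-[(tert-butyldimethylsilyloxy)methyl]-6-(Dec)hexyl]-1-(3-methylbutyl)-1,5-dihydro-2H-pyrrol-2-one, via 9-[(4R)-4-[(tert-butyldimethylsilyloxy)methyl]-6-(Dec)hexyl]-9-borabicyclo[3.3.1]nonane 41 (not isolated)
Conditions: 9-BBN, THF, 0 °C → rt; then 40, PdCl2(dppf) (5 mol %), AsPh3, Cs2CO3, DMF–THF–H2O, 45 °C
Reagents that add atoms: 3-bromo-1-(3-methylbutyl)-1,5-dihydro-2H-pyrrol-2-one 40, CC(C)CCN1CC=C(Br)C1=O
Why: 9-BBN should hydroborate only the monosubstituted terminal alkene (the trisubstituted C1=C10 bond is too hindered), and B-alkyl Suzuki–Miyaura coupling of the primary borane with the α-bromo unsaturated lactam forms the C16–C3' bond.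

Step 18
Reactants: 42 3-[(4R)-4-[(tert-butyldimethylsilyloxy)methyl]-6-(Dec)hexyl]-1-(3-methylbutyl)-1,5-dihydro-2H-pyrrol-2-one
Product: 43 3-[(4R)-4-(hydroxymethyl)-6-(Dec)hexyl]-1-(3-methylbutyl)-1,5-dihydro-2H-pyrrol-2-one
Conditions: HF·pyridine, pyridine, THF, 0 °C → rt
Reagents that add atoms: none
Why: Buffered HF·pyridine desilylates the primary TBS ether under non-basic conditions that should leave the γ-acidic lactam and the trisubstituted alkene alone.

Step 19
Reactants: 43 3-[(4R)-4-(hydroxymethyl)-6-(Dec)hexyl]-1-(3-methylbutyl)-1,5-dihydro-2H-pyrrol-2-one; 44 sulfur trioxide–pyridine complex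
Product: 46 (2R)-2-[2-(Dec)ethyl]-5-[1-(3-methylbutyl)-2-oxo-2,5-dihydro-1H-pyrrol-3-yl]pentyl hydrogen sulfate (CNP0218721.1), via pyridinium sulfate 45 (not isolated)
Conditions: SO3·pyridine (3 equiv), pyridine, rt; then Dowex 50W (H+ form), MeOH–H2O, 0 °C
Reagents that add atoms: sulfur trioxide–pyridine complex 44, [O-]S(=O)(=O)[n+]1ccccc1
Why: O-Sulfation of the primary alcohol by SO3·pyridine gives the pyridinium sulfate, and cation exchange on an acid resin liberates the hydrogen sulfate.

**Compound list**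

1 | but-3-en-1-ol | C=CCCO | starting material
2 | chlorotriisopropylsilane | CC(C)[Si](Cl)(C(C)C)C(C)C | starting material
3 | (but-3-en-1-yloxy)triisopropylsilane | C=CCCO[Si](C(C)C)(C(C)C)C(C)C | intermediate
4 | 2-iodocyclohex-2-en-1-one | O=C1CCCC=C1I | starting material
5 | 9-[4-(triisopropylsilyloxy)butyl]-9-borabicyclo[3.3.1]nonane | CC(C)[Si](OCCCCB1C2CCCC1CCC2)(C(C)C)C(C)C | intermediate
6 | 2-[4-(triisopropylsilyloxy)butyl]cyclohex-2-en-1-one | CC(C)[Si](OCCCCC1=CCCCC1=O)(C(C)C)C(C)C | intermediate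
7 | trimethylaluminium | C[Al](C)C | starting material
8 | iodomethane | CI | starting material
9 | dimethylaluminium (3R)-3-methyl-2-[4-(triisopropylsilyloxy)butyl]cyclohex-1-en-1-olate | C[Al](C)OC1=C(CCCCO[Si](C(C)C)(C(C)C)C(C)C)[C@H](C)CCC1 | intermediate
10 | lithium trimethyl{[(3R)-3-methyl-2-[4-(triisopropylsilyloxy)butyl]cyclohex-1-en-1-yl]oxy}aluminate | [Li+].C[Al-](C)(C)OC1=C(CCCCO[Si](C(C)C)(C(C)C)C(C)C)[C@H](C)CCC1 | intermediate
11 | (2R,3R)-2,3-dimethyl-2-[4-(triisopropylsilyloxy)butyl]cyclohexan-1-one | CC(C)[Si](OCCCC[C@@]1(C)C(=O)CCC[C@H]1C)(C(C)C)C(C)C | intermediate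
12 | chlorotrimethylsilane | C[Si](C)(C)Cl | starting material
13 | lithium (5R,6R)-5,6-dimethyl-6-[4-(triisopropylsilyloxy)butyl]cyclohex-1-en-1-olate | CC(C)[Si](OCCCC[C@@]1(C)C([O-])=CCC[C@H]1C)(C(C)C)C(C)C.[Li+] | intermediate
14 | triisopropyl{4-[(1R,6R)-1,6-dimethyl-2-(trimethylsilyloxy)cyclohex-2-en-1-yl]butoxy}silane | CC(C)[Si](OCCCC[C@@]1(C)C(O[Si](C)(C)C)=CCC[C@H]1C)(C(C)C)C(C)C | intermediate
15 | 4-methylpent-3-en-2-one (mesityl oxide) | CC(C)=CC(C)=O | starting material
16 | (2R,3R,6RS)-2,3-dimethyl-6-(2-methyl-4-oxopentan-2-yl)-2-[4-(triisopropylsilyloxy)butyl]cyclohexan-1-one (C5 epimers) | CC(C)[Si](OCCCC[C@@]1(C)C(=O)C(CC[C@H]1C)C(C)(C)CC(C)=O)(C(C)C)C(C)C | intermediate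
17 | (7R,8R)-8a-hydroxy-4,4,7,8-tetramethyl-8-[4-(triisopropylsilyloxy)butyl]octahydronaphthalen-2(1H)-one (aldol ketol, epimers at C5 and C10) | CC(C)[Si](OCCCC[C@@]1(C)C2(O)CC(=O)CC(C)(C)C2CC[C@H]1C)(C(C)C)C(C)C | intermediate
18 | (4aS,7R,8R)-4,4,7,8-tetramethyl-8-[4-(triisopropylsilyloxy)butyl]-4,4a,5,6,7,8-hexahydronaphthalen-2(3H)-one | CC(C)[Si](OCCCC[C@@]1(C)C2=CC(=O)CC(C)(C)[C@@H]2CC[C@H]1C)(C(C)C)C(C)C | intermediate
19 | ethane-1,2-dithiol | SCCS | starting material
20 | 1,3-dithiolane (C2 spiro dithioketal) of enone 18 | CC(C)[Si](OCCCC[C@@]1(C)C2=CC3(SCCS3)CC(C)(C)[C@@H]2CC[C@H]1C)(C(C)C)C(C)C | intermediate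
21 | triisopropyl[4-(Dec)butoxy]silane | CC(C)[Si](OCCCC[C@@]1(C)C2=CCCC(C)(C)[C@@H]2CC[C@H]1C)(C(C)C)C(C)C | intermediate
22 | 4-(Dec)butan-1-ol | OCCCC[C@@]1(C)C2=CCCC(C)(C)[C@@H]2CC[C@H]1C | intermediate
23 | 4-(Dec)butanal | O=CCCC[C@@]1(C)C2=CCCC(C)(C)[C@@H]2CC[C@H]1C | intermediate
24 | 4-(Dec)butanoic acid | OC(=O)CCC[C@@]1(C)C2=CCCC(C)(C)[C@@H]2CC[C@H]1C | intermediate
25 | (R)-4-benzyl-1,3-oxazolidin-2-one | O=C1OC[C@@H](Cc2ccccc2)N1 | starting material
26 | 4-(Dec)butanoic pivalic anhydride | CC(C)(C)C(=O)OC(=O)CCC[C@@]1(C)C2=CCCC(C)(C)[C@@H]2CC[C@H]1C | intermediate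
27 | (4R)-4-benzyl-3-[4-(Dec)butanoyl]-1,3-oxazolidin-2-one | O=C(CCC[C@@]1(C)C2=CCCC(C)(C)[C@@H]2CC[C@H]1C)N3[C@H](Cc4ccccc4)COC3=O | intermediate
28 | 3-iodoprop-1-ene (allyl iodide) | C=CCI | starting material
29 | sodium (Z)-enolate of imide 27 | [Na+].[O-]/C(=C\CC[C@@]1(C)C2=CCCC(C)(C)[C@@H]2CC[C@H]1C)N3[C@H](Cc4ccccc4)COC3=O | intermediate
30 | (4R)-4-benzyl-3-{(2S)-2-[2-(Dec)ethyl]pent-4-enoyl}-1,3-oxazolidin-2-one | C=CC[C@H](CC[C@@]1(C)C2=CCCC(C)(C)[C@@H]2CC[C@H]1C)C(=O)N3[C@H](Cc4ccccc4)COC3=O | intermediate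
31 | (2S)-2-[2-(Dec)ethyl]pent-4-en-1-ol | C=CC[C@H](CC[C@@]1(C)C2=CCCC(C)(C)[C@@H]2CC[C@H]1C)CO | intermediate
32 | tert-butylchlorodimethylsilane | CC(C)(C)[Si](C)(C)Cl | starting material
33 | tert-butyl{[(2S)-2-[2-(Dec)ethyl]pent-4-en-1-yl]oxy}dimethylsilane | C=CC[C@H](CC[C@@]1(C)C2=CCCC(C)(C)[C@@H]2CC[C@H]1C)CO[Si](C)(C)C(C)(C)C | intermediate
34 | 3-methylbutan-1-amine | CC(C)CCN | starting material
35 | 2,5-dimethoxy-2,5-dihydrofuran | COC1C=CC(OC)O1 | starting material
36 | (Z)-but-2-enedial | O=C/C=C\C=O | intermediate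
37 | 1-(3-methylbutyl)-1,5-dihydro-2H-pyrrol-2-one | CC(C)CCN1CC=CC1=O | intermediate
38 | bromine | BrBr | starting material
39 | 3,4-dibromo-1-(3-methylbutyl)pyrrolidin-2-one | CC(C)CCN1CC(Br)C(Br)C1=O | intermediate
40 | 3-bromo-1-(3-methylbutyl)-1,5-dihydro-2H-pyrrol-2-one | CC(C)CCN1CC=C(Br)C1=O | intermediate
41 | 9-[(4R)-4-[(tert-butyldimethylsilyloxy)methyl]-6-(Dec)hexyl]-9-borabicyclo[3.3.1]nonane | C(CC[C@H](CC[C@@]1(C)C2=CCCC(C)(C)[C@@H]2CC[C@H]1C)CO[Si](C)(C)C(C)(C)C)B3C4CCCC3CCC4 | intermediate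
42 | 3-[(4R)-4-[(tert-butyldimethylsilyloxy)methyl]-6-(Dec)hexyl]-1-(3-methylbutyl)-1,5-dihydro-2H-pyrrol-2-one | CC(C)CCN1CC=C(CCC[C@H](CC[C@@]2(C)C3=CCCC(C)(C)[C@@H]3CC[C@H]2C)CO[Si](C)(C)C(C)(C)C)C1=O | intermediate
43 | 3-[(4R)-4-(hydroxymethyl)-6-(Dec)hexyl]-1-(3-methylbutyl)-1,5-dihydro-2H-pyrrol-2-one | CC(C)CCN1CC=C(CCC[C@H](CC[C@@]2(C)C3=CCCC(C)(C)[C@@H]3CC[C@H]2C)CO)C1=O | intermediate
44 | sulfur trioxide–pyridine complex | [O-]S(=O)(=O)[n+]1ccccc1 | starting material
45 | pyridinium (2R)-2-[2-(Dec)ethyl]-5-[1-(3-methylbutyl)-2-oxo-2,5-dihydro-1H-pyrrol-3-yl]pentyl sulfate | CC(C)CCN1CC=C(CCC[C@H](CC[C@@]2(C)C3=CCCC(C)(C)[C@@H]3CC[C@H]2C)COS(=O)(=O)[O-])C1=O.c1cc[nH+]cc1 | intermediate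
46 | (2R)-2-[2-(Dec)ethyl]-5-[1-(3-methylbutyl)-2-oxo-2,5-dihydro-1H-pyrrol-3-yl]pentyl hydrogen sulfate (CNP0218721.1) | CC(C)CCN1CC=C(CCC[C@H](CC[C@@]2(C)C3=CCCC(C)(C)[C@@H]3CC[C@H]2C)COS(=O)(=O)O)C1=O | target

**Step count**

Total step count: 19.
Longest linear sequence: 17 steps (steps 1–14 and 17–19); the lactam branch is steps 15–16.

**Three steps most likely to fail**

Step 6. The thermodynamic preference at C5 may be too small or even reversed, because both ring-B chairs carry similar strain: an axial C11 with two gauche contacts of the equatorial C8 methyl on one side, two axial methyls on the other. Retro-Michael loss of mesityl oxide can also compete with the hindered aldol closure. Fallback, replacing equilibration by a stereospecific inversion of C5: setting out from 16, the unwanted 5-epi enone F1 is taken through the conditions of steps 7 and 8 to the 5-epi dithiolane F2 and the 5-epi alkene F3. A Schenck ene reaction (O2, tetraphenylporphyrin, hν, CH2Cl2, 0 °C) should put oxygen on the less hindered alkene carbon C1, on the face from which H-5 is abstracted, and move the double bond to C5=C10, giving the allylic hydroperoxide F4; PPh3 reduces it to the C1 allylic alcohol F5. Myers reductive transposition (2-nitrobenzenesulfonylhydrazine, PPh3, DEAD, N-methylmorpholine, −30 °C → rt) inverts C1 to the N-allylic sulfonylhydrazine F6, which loses sulfinic acid to the allylic diazene F7. Its retro-ene loss of N2 returns hydrogen to C5 on the face opposite the one it left and restores C1=C10, coming back to the route at 21.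

Step 3. Methylation of the hindered tetrasubstituted aluminate enolate may be slow or unselective (proton quench, O-methylation, enolate equilibration towards C5, eroded trans selectivity). Fallback, separating the two bond formations: setting out from 6, the conjugate addition is run as in step 3 and aluminium enolate 9 is silylated with TMSOTf to the isolable trimethylsilyl enol ether F8. MeLi in THF then cleaves the O–Si bond to the regiodefined, amine-free lithium enolate F9, which is methylated with iodomethane in THF–HMPA (House–Stork regiospecific enolate alkylation), coming back at 11.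

Step 8. On the nickel surface the C1=C10 bond may migrate to the tetrasubstituted C5=C10 position or be saturated. Fallback, avoiding both the thioketal and nickel: setting out from 18, Luche reduction (NaBH4, CeCl3·7H2O, MeOH, 0 °C) gives the C2 allylic alcohol F10 and acetylation (Ac2O, pyridine, DMAP) the allylic acetate F11. Palladium-catalysed hydride substitution (Pd(PPh3)4, LiBHEt3, THF) should deliver hydride to the less hindered C2 terminus of the π-allyl, keeping the double bond at C1=C10 and coming back at 21.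

**Further compounds**

F1 | step 6 | C5 epimer of enone 18, (4aR,7R,8R) | CC(C)[Si](OCCCC[C@@]1(C)C2=CC(=O)CC(C)(C)[C@H]2CC[C@H]1C)(C(C)C)C(C)C
F2 | step 6 | 1,3-dithiolane of F1 | CC(C)[Si](OCCCC[C@@]1(C)C2=CC3(SCCS3)CC(C)(C)[C@H]2CC[C@H]1C)(C(C)C)C(C)C
F3 | step 6 | C5 epimer of alkene 21 | CC(C)[Si](OCCCC[C@@]1(C)C2=CCCC(C)(C)[C@H]2CC[C@H]1C)(C(C)C)C(C)C
F4 | step 6 | C1 allylic hydroperoxide with C5=C10 (oxygen trans to the C11 chain) | CC(C)[Si](OCCCC[C@@]1(C)C2=C(CC[C@H]1C)C(C)(C)CC[C@H]2OO)(C(C)C)C(C)C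
F5 | step 6 | C1 allylic alcohol with C5=C10 (hydroxyl trans to the C11 chain) | CC(C)[Si](OCCCC[C@@]1(C)C2=C(CC[C@H]1C)C(C)(C)CC[C@H]2O)(C(C)C)C(C)C
F6 | step 6 | N-(C1-allylic)-N-(2-nitrobenzenesulfonyl)hydrazine (nitrogen cis to the C11 chain) | CC(C)[Si](OCCCC[C@@]1(C)C2=C(CC[C@H]1C)C(C)(C)CC[C@@H]2N(N)S(=O)(=O)c3ccccc3[N+](=O)[O-])(C(C)C)C(C)C
F7 | step 6 | C1 allylic diazene | CC(C)[Si](OCCCC[C@@]1(C)C2=C(CC[C@H]1C)C(C)(C)CC[C@@H]2N=N)(C(C)C)C(C)C
F8 | step 3 | trimethyl{[(3R)-3-methyl-2-[4-(triisopropylsilyloxy)butyl]cyclohex-1-en-1-yl]oxy}silane | C[Si](C)(C)OC1=C(CCCCO[Si](C(C)C)(C(C)C)C(C)C)[C@H](C)CCC1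
F9 | step 3 | lithium (3R)-3-methyl-2-[4-(triisopropylsilyloxy)butyl]cyclohex-1-en-1-olate | [Li+].[O-]C1=C(CCCCO[Si](C(C)C)(C(C)C)C(C)C)[C@H](C)CCC1
F10 | step 8 | C2 allylic alcohol from enone 18 (C2 epimers) | CC(C)[Si](OCCCC[C@@]1(C)C2=CC(O)CC(C)(C)[C@@H]2CC[C@H]1C)(C(C)C)C(C)C
F11 | step 8 | C2 allylic acetate | CC(C)[Si](OCCCC[C@@]1(C)C2=CC(OC(C)=O)CC(C)(C)[C@@H]2CC[C@H]1C)(C(C)C)C(C)C
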